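**Plan**

- Target 16 is (2R,3R,6R,8S)-2,8-dibromo-3,7,7-trimethyl-11-methylidenespiro[5.5]undecan-3-ol; its locants are kept for all intermediates (ring B = C1–C6 with CHBr at C2 and the carbinol at C3; ring A = C6–C11).
- Retrosynthetic cuts, in order: C11=CH2 (methylenation of a C11 ketone); C9–C10 together with C8–Br (bromine atom-transfer radical cyclisation of a bromomethyl ketone onto the vinyl group on C7); C10–C11 (carbenoid addition to a lactone carbonyl); C3–O and C2–Br (bromolactonisation); C6–C7 (Ireland–Claisen); the ester C–O bond.
- Enabling feature: the C8 bromide is γ to C11 through C9 and C10 and sits on a secondary carbon beside the quaternary C7, where ionic substitution is shut off but a carbon radical can still pick up bromine; ring B carries no alkene at that point.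
- Forward: ring B is bought with acid 1; C6–C7 is made by rearrangement of the prenyl ester; the acid is resolved; lactonisation finishes ring B; one carbon (C10) is added; ring A closes last at the spiro centre C6; the methylene is put on at the end.
- Stereochemistry: C6 from resolution of acid 6; C2 and C3 from C6, because the carboxyl delivers O3 to its own face and bromine enters anti; C8 in the bromine transfer that ends the cyclisation.

Key step: step 7

Assumption: 1-phenylethylamine is used as the enantiomer whose salt with the (S)-acid is the less soluble diastereomer.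

**Route**

Step 1
Reactants: 1 4-methylcyclohex-3-ene-1-carboxylic acid (racemic); 2 3-methylbut-2-en-1-ol
Product: 3 3-methylbut-2-en-1-yl 4-methylcyclohex-3-ene-1-carboxylate
Conditions: DCC (1.1 equiv), DMAP (0.1 equiv), CH2Cl2, 0 °C → rt
Reagents that add atoms: none
Why: Steglich esterification: carbodiimide activation with DMAP as acyl-transfer catalyst esterifies the primary allylic alcohol under neutral conditions that leave both alkenes alone; the stereocentre of 1 does not matter because it is erased on enolisation in step 2.

Step 2
Reactants: 3 3-methylbut-2-en-1-yl 4-methylcyclohex-3-ene-1-carboxylate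
Product: 6 racemic 4-methyl-1-(2-methylbut-3-en-2-yl)cyclohex-3-ene-1-carboxylic acid, via silyl ketene acetal 4 (not isolated), via trimethylsilyl ester 5 (not isolated)
Conditions: LDA (1.2 equiv), THF, −78 °C; TMSCl (1.5 equiv), −78 °C → 65 °C; 1 M HCl, rt
Reagents that add atoms: none
Why: Ireland–Claisen rearrangement: O-silylation of the ester enolate gives a ketene acetal that rearranges through a chair [3,3] transition state, bonding the α-carbon (C6) to the dimethyl-substituted prenyl terminus (C7) and leaving the vinyl group C8=C9; formation of the C=O bond pays for the two adjacent quaternary carbons, and the acid is racemic because the faces of the ketene acetal differ only in the distant ring alkene.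

Step 3
Reactants: 6 racemic 4-methyl-1-(2-methylbut-3-en-2-yl)cyclohex-3-ene-1-carboxylic acid; 7 1-phenylethylamine
Product: 8 1-phenylethylammonium (S)-4-methyl-1-(2-methylbut-3-en-2-yl)cyclohex-3-ene-1-carboxylate
Conditions: 7 (0.55 equiv; the enantiomer that crystallises with the (S)-acid), EtOAc, 60 °C → 4 °C; salt recrystallised from EtOAc–EtOH until its optical rotation stays constant
Reagents that add atoms: none
Why: Classical resolution through diastereomeric salts (half-equivalent method): the less soluble salt of the (S)-acid should crystallise while the (R)-acid stays in the liquor as free acid; no bond at C6 is touched, and the assignment would be secured by X-ray diffraction of lactone 10 using the anomalous scattering of bromine.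

Step 4
Reactants: 8 1-phenylethylammonium (S)-4-methyl-1-(2-methylbut-3-en-2-yl)cyclohex-3-ene-1-carboxylate
Product: 9 (S)-4-methyl-1-(2-methylbut-3-en-2-yl)cyclohex-3-ene-1-carboxylic acid
Conditions: 1 M HCl, MTBE, 0 °C
Reagents that add atoms: none
Why: Acid–base exchange: HCl protonates the carboxylate, the amine hydrochloride stays in water and the acid is extracted; C6 carries no hydrogen and cannot racemise.

Step 5
Reactants: 9 (S)-4-methyl-1-(2-methylbut-3-en-2-yl)cyclohex-3-ene-1-carboxylic acid
Product: 10 (1R,4S,6R)-6-bromo-1-methyl-4-(2-methylbut-3-en-2-yl)-2-oxabicyclo[2.2.2]octan-3-one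
Conditions: NBS (1.05 equiv), MeCN, 0 °C, dark
Reagents that add atoms: N-bromosuccinimide, O=C1CCC(=O)N1Br
Why: Bromolactonisation: the bromonium ion forms on the electron-rich trisubstituted ring alkene in preference to the hindered monosubstituted vinyl group, and the carboxyl, held axial by the equatorial tert-alkyl group on C6, opens it at the tertiary carbon C3 (Markovnikov) from its own face, so O3 ends up cis to C11 and the C2 bromine anti to O3 (2R,3R in target locants), both fixed by C6.

Step 6
Reactants: 10 (1R,4S,6R)-6-bromo-1-methyl-4-(2-methylbut-3-en-2-yl)-2-oxabicyclo[2.2.2]octan-3-one; 11 dibromomethane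
Product: 14 2-bromo-1-[(1S,3R,4R)-3-bromo-4-hydroxy-4-methyl-1-(2-methylbut-3-en-2-yl)cyclohexyl]ethan-1-one, via bromomethyllithium 12 (not isolated), via lithium lactol alkoxide 13 (not isolated)
Conditions: 10 and 11 (3 equiv) in THF, −78 °C; n-BuLi (2.5 equiv) added slowly; AcOH (5 equiv) in THF at −78 °C, then rt
Reagents that add atoms: none
Why: Addition of a lithium carbenoid to a lactone: bromomethyllithium, formed by Br/Li exchange in the presence of the substrate, adds once to the lactone carbonyl because the tetrahedral lithium alkoxide persists at −78 °C, and the acidic quench at that temperature releases the hydroxy ketone as ring B relaxes from boat to chair; the C2 bromide and the three stereocentres are not touched.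

Step 7
Reactants: 14 2-bromo-1-[(1S,3R,4R)-3-bromo-4-hydroxy-4-methyl-1-(2-methylbut-3-en-2-yl)cyclohexyl]ethan-1-one
Product: 15 (2R,3R,6S,8S)-2,8-dibromo-3-hydroxy-3,7,7-trimethylspiro[5.5]undecan-11-one
Conditions: CuBr (20 mol %), tris(2-pyridylmethyl)amine (20 mol %), degassed 1,2-dichloroethane (0.02 M), 60 °C
Reagents that add atoms: none
Why: Monovalent copper (CuBr with the tetradentate amine) abstracts the bromine atom at C10 to give an electrophilic α-keto radical and a CuBr2 complex; the radical adds to the terminal vinyl carbon C9, and the secondary C8 radical so formed takes a bromine atom back from the divalent copper bromide, which regenerates the catalyst and leaves a neopentyl C–Br bond that no ionic substitution could have made. The closest known reaction type is the copper-catalysed halogen atom-transfer radical cyclisation (Kharasch type) of α-halo ketones and α-halo-β-keto esters to 4-halocyclohexanones. Ring A closes in the 6-endo-trig mode through the C9–C10 bond, because a carbonyl inside the forming ring strains the 5-exo transition state and attack at C8 is further slowed by the adjacent quaternary C7, while the two quaternary carbons C6 and C7 hold radical and alkene close. The new stereocentre C8 is fixed in the bromine transfer: ring B keeps C7 equatorial and the C11 carbonyl axial (the other chair would set C7 and the C2 bromine 1,3-diaxial), the ring A chair in which the carbonyl eclipses C6–C1 (C1 equatorial and C5 axial on ring A) should be preferred since its C=O dipole lies favourably to the equatorial C2–Br dipole with the oxygen over the polarised axial C2–H, and the bulky copper bromide then delivers bromine equatorially at C8, anti to the axial C5 methylene and therefore cis to C1 (8S). The step needs chemoselective activation of the C10–Br bond (the unactivated C2 bromide and the product C8 bromide are inert to CuBr), 6-endo regioselectivity and this facial selectivity; the last is relayed only across the spiro centre, so the C8 epimer, a diastereomer, is expected as a by-product to be removed by chromatography at this stage.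

Step 8
Reactants: 15 (2R,3R,6S,8S)-2,8-dibromo-3-hydroxy-3,7,7-trimethylspiro[5.5]undecan-11-one
Product: 16 (2R,3R,6R,8S)-2,8-dibromo-3,7,7-trimethyl-11-methylidenespiro[5.5]undecan-3-ol
Conditions: Cp2TiMe2 (4 equiv), toluene–THF, 70 °C, dark
Reagents that add atoms: dimethyltitanocene, [CH3-].[CH3-].[Ti+4].c1cc[cH-]c1.c1cc[cH-]c1
Why: Petasis methylenation: on heating, Cp2TiMe2 loses methane to give the titanium methylidene, which exchanges the oxygen of the hindered C11 carbonyl for CH2 by [2+2] cycloaddition and cycloreversion; the reagent is not basic, so neither enolisation toward C10 with 1,3-displacement of the C8 bromide nor alkoxide-driven epoxide closure at C2–C3 should interfere, and the excess covers the free tertiary hydroxyl, which is returned on aqueous work-up.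

**Compound list**

1 | 4-methylcyclohex-3-ene-1-carboxylic acid (racemic) | CC1=CCC(CC1)C(=O)O | starting material
2 | 3-methylbut-2-en-1-ol | CC(C)=CCO | starting material
3 | 3-methylbut-2-en-1-yl 4-methylcyclohex-3-ene-1-carboxylate (racemic) | CC(C)=CCOC(=O)C1CCC(C)=CC1 | intermediate
4 | silyl ketene acetal, trimethyl{[(3-methylbut-2-en-1-yl)oxy](4-methylcyclohex-3-en-1-ylidene)methoxy}silane | CC(C)=CCOC(O[Si](C)(C)C)=C1CCC(C)=CC1 | intermediate (not isolated)
5 | trimethylsilyl 4-methyl-1-(2-methylbut-3-en-2-yl)cyclohex-3-ene-1-carboxylate (racemic) | C[Si](C)(C)OC(=O)C1(C(C)(C)C=C)CCC(C)=CC1 | intermediate (not isolated)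
6 | racemic 4-methyl-1-(2-methylbut-3-en-2-yl)cyclohex-3-ene-1-carboxylic acid | OC(=O)C1(C(C)(C)C=C)CCC(C)=CC1 | intermediate
7 | 1-phenylethylamine (resolving agent, one enantiomer; amine stereochemistry not shown here or in 8) | CC(N)c1ccccc1 | starting material
8 | 1-phenylethylammonium (S)-4-methyl-1-(2-methylbut-3-en-2-yl)cyclohex-3-ene-1-carboxylate | [O-]C(=O)[C@@]1(C(C)(C)C=C)CCC(C)=CC1.CC([NH3+])c1ccccc1 | intermediate
9 | (S)-4-methyl-1-(2-methylbut-3-en-2-yl)cyclohex-3-ene-1-carboxylic acid | OC(=O)[C@@]1(C(C)(C)C=C)CCC(C)=CC1 | intermediate
10 | (1R,4S,6R)-6-bromo-1-methyl-4-(2-methylbut-3-en-2-yl)-2-oxabicyclo[2.2.2]octan-3-one | O=C1[C@@]2(C(C)(C)C=C)CC[C@@](C)(O1)[C@H](Br)C2 | intermediate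
11 | dibromomethane | BrCBr | starting material
12 | bromomethyllithium | [Li]CBr | intermediate (not isolated)
13 | lithium lactol alkoxide, lithium (1R,4S,6R)-6-bromo-3-(bromomethyl)-1-methyl-4-(2-methylbut-3-en-2-yl)-2-oxabicyclo[2.2.2]octan-3-olate (configuration at the new alkoxide carbon not defined) | [Li+].[O-]C1(CBr)[C@@]2(C(C)(C)C=C)CC[C@@](C)(O1)[C@H](Br)C2 | intermediate (not isolated)
14 | 2-bromo-1-[(1S,3R,4R)-3-bromo-4-hydroxy-4-methyl-1-(2-methylbut-3-en-2-yl)cyclohexyl]ethan-1-one | BrCC(=O)[C@@]1(C(C)(C)C=C)CC[C@@](C)(O)[C@H](Br)C1 | intermediate
15 | (2R,3R,6S,8S)-2,8-dibromo-3-hydroxy-3,7,7-trimethylspiro[5.5]undecan-11-one (target locants) | O=C1CC[C@H](Br)C(C)(C)[C@@]12CC[C@@](C)(O)[C@H](Br)C2 | intermediate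
16 | (2R,3R,6R,8S)-2,8-dibromo-3,7,7-trimethyl-11-methylidenespiro[5.5]undecan-3-ol | C=C1CC[C@H](Br)C(C)(C)[C@@]12CC[C@@](C)(O)[C@H](Br)C2 | target

**Count**

Total steps: 8. Longest linear sequence: 8 steps (1 → 16).

**Steps most likely to fail**

1. Step 7 (key step). The process at risk is poor facial selectivity in the bromine transfer to the C8 radical, because the two faces are told apart only by the C2 bromine on the far side of the spiro centre; 5-exo closure and simple reduction of the C10 radical are lesser worries. The fallback keeps the C9–C10/C8–Br closure but adds a second activating group, so that a chiral reagent and not the substrate fixes C8. It sets out from lactone 10, which is opened with the lithium enolate of tert-butyl acetate (LDA, tert-butyl acetate, THF, −78 → −20 °C) to tert-butyl 3-[(1S,3R,4R)-3-bromo-4-hydroxy-4-methyl-1-(2-methylbut-3-en-2-yl)cyclohexyl]-3-oxopropanoate F1. NBS with catalytic Mg(ClO4)2 in MeCN at 0 °C then brominates C10 to give tert-butyl 2-bromo-3-[(1S,3R,4R)-3-bromo-4-hydroxy-4-methyl-1-(2-methylbut-3-en-2-yl)cyclohexyl]-3-oxopropanoate F2. F2 is cyclised as its chelate with Mg(ClO4)2 and a C2-symmetric bis(oxazoline) ligand under Et3B/O2 initiation in toluene at −78 °C, a bromine atom-transfer cyclisation of an α-bromo-β-keto ester under chiral Lewis acid control. The ligand enantiomer is chosen so that shielding of one face of the chelated C10 radical leads to the ring A chair with the ester equatorial and, by equatorial bromine transfer cis to the ester, to the 8S bromide tert-butyl (2R,3R,6S,8S)-2,8-dibromo-3-hydroxy-3,7,7-trimethyl-11-oxospiro[5.5]undecane-10-carboxylate F3. CF3CO2H in CH2Cl2 at 0 °C removes the tert-butyl group and the β-keto acid loses CO2 on gentle warming in toluene, which brings the material back to ketone 15; steps 6 and 7 are bypassed.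

2. Step 6. The process at risk is decomposition of the carbenoid faster than its addition to the congested lactone carbonyl, or collapse of the adduct before the quench followed by a second addition. The fallback uses a more persistent nucleophile and a separate reduction. It sets out from lactone 10, to which dibromomethyllithium (from 11 and LDA, THF, −78 °C, a carbenoid that lasts at this temperature) is added; quenching with AcOH at −78 °C gives 2,2-dibromo-1-[(1S,3R,4R)-3-bromo-4-hydroxy-4-methyl-1-(2-methylbut-3-en-2-yl)cyclohexyl]ethan-1-one F4. Diethyl phosphite and Et3N in THF at 0 °C then take off one of the two geminal bromines (halophilic attack of the phosphite, protonation of the enolate), and the route is rejoined at bromomethyl ketone 14.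

3. Step 3. The process at risk is co-crystallisation of the two diastereomeric salts as a solid solution, since the enantiomers of 6 differ only in where the distant ring alkene lies. The fallback separates the enantiomers after lactonisation instead of by salt formation. It sets out from racemic acid 6, which is bromolactonised under the conditions of step 5 to the racemic lactone (1RS,4SR,6RS)-6-bromo-1-methyl-4-(2-methylbut-3-en-2-yl)-2-oxabicyclo[2.2.2]octan-3-one F5, a rigid neutral compound whose enantiomers are separated by preparative chromatography on an amylose tris(3,5-dimethylphenylcarbamate) stationary phase. The (1R,4S,6R) enantiomer is lactone 10, where the route continues; steps 3 and 4 fall away.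

**Further compounds**

F1 | step 7 | tert-butyl 3-[(1S,3R,4R)-3-bromo-4-hydroxy-4-methyl-1-(2-methylbut-3-en-2-yl)cyclohexyl]-3-oxopropanoate | CC(C)(C)OC(=O)CC(=O)[C@@]1(C(C)(C)C=C)CC[C@@](C)(O)[C@H](Br)C1
F2 | step 7 | tert-butyl 2-bromo-3-[(1S,3R,4R)-3-bromo-4-hydroxy-4-methyl-1-(2-methylbut-3-en-2-yl)cyclohexyl]-3-oxopropanoate (both configurations at the brominated carbon) | CC(C)(C)OC(=O)C(Br)C(=O)[C@@]1(C(C)(C)C=C)CC[C@@](C)(O)[C@H](Br)C1
F3 | step 7 | tert-butyl (2R,3R,6S,8S)-2,8-dibromo-3-hydroxy-3,7,7-trimethyl-11-oxospiro[5.5]undecane-10-carboxylate (C10 epimerisable, not specified) | O=C1C(C(=O)OC(C)(C)C)C[C@H](Br)C(C)(C)[C@@]12CC[C@@](C)(O)[C@H](Br)C2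
F4 | step 6 | 2,2-dibromo-1-[(1S,3R,4R)-3-bromo-4-hydroxy-4-methyl-1-(2-methylbut-3-en-2-yl)cyclohexyl]ethan-1-one | BrC(Br)C(=O)[C@@]1(C(C)(C)C=C)CC[C@@](C)(O)[C@H](Br)C1
F5 | step 3 | racemic (1RS,4SR,6RS)-6-bromo-1-methyl-4-(2-methylbut-3-en-2-yl)-2-oxabicyclo[2.2.2]octan-3-one (both enantiomers written) | O=C1[C@@]2(C(C)(C)C=C)CC[C@@](C)(O1)[C@H](Br)C2.O=C1[C@]2(C(C)(C)C=C)CC[C@](C)(O1)[C@@H](Br)C2
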